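**Assumption:** isofraxidin (3) and nerol (1) are taken as catalogue compounds; 1 is used free of its E isomer, because the olefin geometry is translated directly into the relative configuration of C2'/C3'.

**Compound numbers used throughout:** 1 nerol; 2 (2S,3R)-2,3-epoxynerol; 3 isofraxidin; 4 terminal epoxide (Payne isomer of 2, formed and consumed in the flask); 5 target. Coumarin atoms are numbered O1, C2 … C8a; chain atoms are C1' (OCH2) to C7'.

## Analysis of the target

The target (5) is isofraxidin alkylated on O7: a coumarin (benzo ring C4a–C5–C6–C7–C8–C8a fused to the pyran-2-one ring O1–C2–C3–C4) with methoxy groups on C6 and C8, joined through O7 to the chain C1'H2–C2'H(OH)–C3'(OH)(CH3)–C4'H2–C5'H2–C6'H=C7'(CH3)2. The only stereocentres are the contiguous pair C2' (secondary carbinol, R) and C3' (tertiary carbinol, R). Their relative configuration is that of a syn addition of two oxygens to an E (geranyl-type) C2'=C3' olefin or, equivalently, of an anti addition to the Z (neryl-type) olefin. C3' carries two alkyl arms of nearly equal size (CH3 and CH2CH2CH=CMe2), so neither its own configuration nor that of C2' can be set by 1,2-induction from C3'; the pair has to be written by an olefin geometry through a stereospecific oxygen transfer. The second olefin, C6'=C7', is more electron-rich and more open than any C2'=C3' olefin next to the allylic oxygen, so undirected electrophilic oxidants choose the wrong site. O7 is flanked by two methoxy groups and conjugated with the lactone carbonyl (a hindered, weak nucleophile); the lactone O1–C2 opens in base, the unit C4=C3–C2=O is a Michael acceptor and reducible (no organometallic or low-valent-metal chemistry once the coumarin is present), and the tertiary alcohol/trisubstituted olefin pair is acid-sensitive. The feature that invites the key move is the glycerol-like array O7–C1'–C2'(O)–C3'(O): in three contiguous oxygenated carbons an oxirane can migrate between C2'–C3' and C1'–C2', so that the C1' electrophile, both hydroxyls and the C2' configuration can all come out of one equilibrating epoxy alcohol.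

## Retrosynthetic reasoning

**Cut 1: O7–C1'.** This is the only bond between the aromatic half and the chain, and cutting it leads to 3 and a C10 electrophile. The electrophile chosen is the terminal epoxide 4. Its C1' is an unhindered primary carbon, the one kind of centre at which the hindered, delocalised aryloxide of 3 can be expected to react cleanly by SN2. Ring opening releases the C2' hydroxyl at once, with the C3' hydroxyl already free, so no protecting group is needed. Cutting a C–C bond of the chain instead (C2'–C3' or C3'–C4') would require carbanions β to the aryloxy group or organometallic reagents next to the coumarin. The forward reaction must attack C1' only and must spare the lactone.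

**Cut 2: the oxirane shift from 4 back to 2.** Compound 4 is not prepared as such; it is the Payne isomer of the 2,3-epoxy alcohol 2. In the forward direction the C1 alkoxide of 2 displaces the oxirane oxygen at C2 from the rear, so the oxirane moves from C2–C3 to C1–C2, C2 is inverted and C3 is untouched. The two isomers interconvert under base and only 4 is drained by the aryloxide, so cuts 1 and 2 are run as one operation (step 2, the key step). The gain is that the diad can be written on an allylic alcohol, where the hydroxyl steers the oxidant to the right olefin. The alternatives would be the aryl ether, or a chiral-pool tertiary vinyl carbinol in which C3' would have to induce C2' through two alkyl arms of like size. Book-keeping: (2'R,3'R)-5 requires (2R,3R)-4, which requires (2S,3R)-2, a cis-2,3-epoxide.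

**Cut 3: the two C–O bonds of the oxirane of 2.** This leads to the Z allylic alcohol 1. The forward reaction is a hydroxyl-directed, catalyst-controlled asymmetric epoxidation. The allylic hydroxyl binds the chiral titanium catalyst, so only C2=C3 is oxidised and C6=C7 is left alone. The Z geometry fixes the cis relation of the hydroxymethyl group and the homoprenyl arm, and the catalyst enantiomer fixes the absolute sense. The E isomer of 1 would end as the C3' epimer of 5 and is therefore excluded.

## Alternatives that were turned down

**Alternative 1: O-geranylation, then asymmetric dihydroxylation (the textbook route).**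
- Disconnection: the two bonds C2'–OH and C3'–OH, made on a pre-formed ether (O7–C1' by Williamson alkylation).
- Forward key step: O-geranylation of 3 (allylic bromide, K2CO3) would give ether A1, followed by Sharpless asymmetric dihydroxylation [K2OsO2(OH)4 cat., K3Fe(CN)6, K2CO3, phthalazine-bridged cinchona ligand, t-BuOH/H2O]. Syn addition to the E olefin would give the right relative configuration.
- Why turned down: A1 has two trisubstituted olefins and the osmium–ligand oxidant is electrophilic. C2'=C3' is deactivated by the allylic aryloxy group, while C6'=C7' is an unperturbed, open isopropylidene. The expected product is therefore the 6',7'-diol A2 (6'R with the dihydroquinidine ligand series), and forcing the reaction would give a tetraol. A1 has no hydroxyl to direct the oxidant, and masking and unmasking C6'=C7' would cost three or more steps.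

**Alternative 2: C2'–C3' reductive cross-pinacol union.**
- Disconnection: C2'–C3', the bond between the two carbinol carbons (two acceptor carbons of like polarity).
- Forward key step: reductive cross-coupling of aldehyde A3 with ketone A4 [SmI2 (divalent samarium) or low-valent titanium]. It would form the chain and both stereocentres in one step.
- Why turned down:
  - There is no stereochemical handle: the two faces of A4 differ only by CH3 against CH2CH2R, and no catalyst-controlled enantioselective aldehyde–ketone cross-pinacol of two aliphatic partners can be counted on. Four stereoisomers of 5 would result.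
  - A3 carries the aryloxide on the carbon α to the carbonyl. Ketyl or carbanion character at C2' expels it (reductive cleavage of C1'–O7), and the same β-elimination defeats other C2' carbanion equivalents.
  - The unit C4=C3–C2=O of the coumarin is reduced by the same electron donors.
  - A repair (chain built without the coumarin, with protecting groups) is much longer.

**Alternative 3: pyranone closure at carbon (C4–C4a).**
- Disconnection: C4–C4a, closing the pyranone ring at carbon instead of at O1.
- Forward key step: intramolecular 6-endo-dig hydroarylation of aryl propiolate A5 [Pd(OAc)2 in CF3CO2H (divalent palladium) or a cationic monovalent gold complex such as Ph3PAuNTf2]. Regiochemistry would be unambiguous: C4a is the only free position ortho to O1 and is para to O7.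
- Why turned down:
  - The coumarin nucleus can be bought as 3, so the closure wins nothing.
  - A5 needs a non-commercial 3-alkoxy-2,4-dimethoxyphenol (several steps of formylation and oxidation from a pyrogallol ether).
  - The whole problem of the diad remains unsolved upstream.
  - The electrophilic metal/acid medium threatens the C3' tertiary alcohol and C6'=C7' (cycloetherification), so diol protection would have to be added.

Key step: step 2

## Route

Step 1
Reactants: 1 nerol [(2Z)-3,7-dimethylocta-2,6-dien-1-ol]
Product: 2 (2S,3R)-2,3-epoxynerol {[(2S,3R)-3-methyl-3-(4-methylpent-3-en-1-yl)oxiran-2-yl]methanol}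
Conditions: Ti(OiPr)4 (10 mol%), L-(+)-diethyl tartrate (12 mol%), t-BuOOH (1.5 equiv), 4 Å MS, CH2Cl2, −20 °C
Reagents that add atoms: tert-butyl hydroperoxide, CC(C)(C)OO
Why: Katsuki–Sharpless asymmetric epoxidation: the tetravalent titanium–tartrate catalyst binds the allylic hydroxyl and the hydroperoxide, so oxygen goes only to C2=C3 and the distal C6=C7 olefin is left alone. With the L-(+)-tartrate ester oxygen is delivered to the lower face of the allylic alcohol drawn with C1 at the lower right, which sets C2 as S; the syn transfer onto the Z olefin places CH2OH and the homoprenyl arm cis and thereby sets C3 as R.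

Step 2
Reactants: 2 (2S,3R)-2,3-epoxynerol; 3 isofraxidin (7-hydroxy-6,8-dimethoxy-2H-chromen-2-one), used as its potassium aryloxide generated in the flask
Product: 5 7-{[(2R,3R)-2,3-dihydroxy-3,7-dimethyloct-6-en-1-yl]oxy}-6,8-dimethoxy-2H-chromen-2-one, via terminal epoxide 4 (not isolated)
Conditions: 3 (2.0 equiv), KOt-Bu (2.2 equiv), t-BuOH, 80 °C, slow addition of 2; then AcOH
Reagents that add atoms: none
Why: Tandem Payne rearrangement–aryloxide opening; the closest known reaction type is the base-mediated Payne equilibration of a 2,3-epoxy-1-ol with in situ capture of the 1,2-epoxy-3-ol at C1 by a thiolate or aryloxide. The alkoxide of 2 displaces the oxirane oxygen at C2 from the rear, which moves the oxirane to C1–C2 and gives the tertiary alkoxide of 4; 2 and 4 equilibrate, only 4 offers an unhindered primary carbon, and the aryloxide of 3 drains the equilibrium by SN2 attack at C1' (Curtin–Hammett), forming the O7–C1' bond. No ring of the target is closed; the transient oxirane of 4 is closed 3-exo-tet and opened again. C3' (R, from step 1) is not touched; C2' is inverted once, S to R, by the intramolecular displacement and then keeps its configuration because the aryloxide attacks C1'. The step needs C1' over C2' selectivity, which the substrate secures: in 2, C2 lies next to the fully substituted C3 (neopentyl-like) and C3 itself is tertiary, whereas C1' of 4 is a free terminal methylene. It also needs the lactone to survive: before alkylation 3 is a 7-oxido coumarin (a vinylogous carboxylate) that should resist the bulky tert-butoxide, any lactone opened afterwards should reclose on acidification as long as C3=C4 stays Z, and the isolated C6'=C7' olefin is inert to base. Excess aryloxide and slow addition of 2 should suppress attack of alkoxides on the epoxides, and the excess of 3 is recovered.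

## Compound list

1 | nerol, (2Z)-3,7-dimethylocta-2,6-dien-1-ol | CC(C)=CCC/C(C)=C\CO | starting material
2 | (2S,3R)-2,3-epoxynerol, [(2S,3R)-3-methyl-3-(4-methylpent-3-en-1-yl)oxiran-2-yl]methanol | OC[C@@H]1O[C@]1(C)CCC=C(C)C | intermediate
3 | isofraxidin, 7-hydroxy-6,8-dimethoxy-2H-chromen-2-one | COc1cc2ccc(=O)oc2c(OC)c1O | starting material
4 | (2R)-6-methyl-2-[(2R)-oxiran-2-yl]hept-5-en-2-ol (Payne isomer of 2, present as its alkoxide) | C1O[C@H]1[C@](C)(O)CCC=C(C)C | intermediate
5 | 7-{[(2R,3R)-2,3-dihydroxy-3,7-dimethyloct-6-en-1-yl]oxy}-6,8-dimethoxy-2H-chromen-2-one | COc1cc2ccc(=O)oc2c(OC)c1OC[C@@H](O)[C@](C)(O)CCC=C(C)C | target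

## Step count and risk

Total step count: 2. Longest linear sequence: 2 steps (1 → 2 → 5); 3 enters in step 2.

The route has only two steps, so both are assessed; there are no further steps to rank.

**Step 2 (key step).** Most likely to go wrong:
- Slow capture of 4. The aryloxide of 3 is hindered by the two flanking methoxy groups and delocalised into the lactone, so attack of alkoxides on the epoxides (oligomerisation of 2 and 4) may compete.
- Loss of the lactone. Each aryloxide consumed is replaced by an alkoxide, so the medium turns more basic as the reaction proceeds. The lactone of the product may then open, followed by Z to E isomerisation of the opened cinnamate (which would block relactonisation) or by alkylation of the liberated O1 phenoxide.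
- Direct attack of the aryloxide at C2 of 2 is the least likely failure.

Fallback, setting out from 1 and 3 and coming back to the route at 5: compound 1 would be epoxidised with the enantiomeric catalyst [Ti(OiPr)4, D-(−)-diethyl tartrate, t-BuOOH, 4 Å MS, CH2Cl2, −20 °C] to (2R,3S)-2,3-epoxynerol F1. Mitsunobu etherification of F1 with 3 (PPh3, DIAD, THF, 0 °C to rt) would give, under neutral conditions, the epoxy ether 7-{[(2R,3S)-3-methyl-3-(4-methylpent-3-en-1-yl)oxiran-2-yl]methoxy}-6,8-dimethoxy-2H-chromen-2-one F2. Acid-catalysed hydrolysis (cat. HClO4, THF/H2O, 0 °C) would then open the oxirane at the tertiary carbon C3' with inversion and leave C2' untouched, giving 5. This changes the approach: the union is made at the intact primary alcohol without base, and the inversion is moved from C2' (base) to C3' (acid), which is why the enantiomeric epoxide is needed. Its own weak point is partial loss of stereospecificity at C3' through an open tertiary cation.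

**Step 1.** Most likely to go wrong:
- Incomplete enantioface selection and slow turnover, because in a Z, 3,3-disubstituted allylic alcohol the cis substituent sits close to the tartrate ligand.
- Carry-through of any E isomer of 1 as a diastereomeric epoxide, which would end as the C3' epimer of 5.
- Titanium-promoted opening of the trisubstituted epoxy alcohol during a long reaction or work-up.

Fallback, setting out from 2 of insufficient stereochemical purity and coming back to the route at 2: acylation with 4-nitrobenzoyl chloride (Et3N, CH2Cl2, 0 °C) would give the ester [(2S,3R)-3-methyl-3-(4-methylpent-3-en-1-yl)oxiran-2-yl]methyl 4-nitrobenzoate F3, which is expected to be crystalline. Recrystallisation should remove the minor enantiomer and the diastereomer, and mild methanolysis (K2CO3, MeOH, 0 °C) would return 2. Purity would then be secured by crystallisation of a derivative and not by the catalyst alone.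

## Further compounds

F1 | step 2 | (2R,3S)-2,3-epoxynerol, [(2R,3S)-3-methyl-3-(4-methylpent-3-en-1-yl)oxiran-2-yl]methanol | OC[C@H]1O[C@@]1(C)CCC=C(C)C
F2 | step 2 | 7-{[(2R,3S)-3-methyl-3-(4-methylpent-3-en-1-yl)oxiran-2-yl]methoxy}-6,8-dimethoxy-2H-chromen-2-one | COc1cc2ccc(=O)oc2c(OC)c1OC[C@H]1O[C@@]1(C)CCC=C(C)C
F3 | step 1 | [(2S,3R)-3-methyl-3-(4-methylpent-3-en-1-yl)oxiran-2-yl]methyl 4-nitrobenzoate | O=C(OC[C@@H]1O[C@]1(C)CCC=C(C)C)c1ccc(cc1)[N+](=O)[O-]
A1 | alternative 1 | 7-{[(2E)-3,7-dimethylocta-2,6-dien-1-yl]oxy}-6,8-dimethoxy-2H-chromen-2-one | COc1cc2ccc(=O)oc2c(OC)c1OC/C=C(\C)CCC=C(C)C
A2 | alternative 1 | 7-{[(2E,6R)-6,7-dihydroxy-3,7-dimethyloct-2-en-1-yl]oxy}-6,8-dimethoxy-2H-chromen-2-one | COc1cc2ccc(=O)oc2c(OC)c1OC/C=C(\C)CC[C@@H](O)C(C)(C)O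
A3 | alternative 2 | [(6,8-dimethoxy-2-oxo-2H-chromen-7-yl)oxy]acetaldehyde | COc1cc2ccc(=O)oc2c(OC)c1OCC=O
A4 | alternative 2 | 6-methylhept-5-en-2-one | CC(=O)CCC=C(C)C
A5 | alternative 3 | 3-{[(2R,3R)-2,3-dihydroxy-3,7-dimethyloct-6-en-1-yl]oxy}-2,4-dimethoxyphenyl prop-2-ynoate | C#CC(=O)Oc1ccc(OC)c(OC[C@@H](O)[C@](C)(O)CCC=C(C)C)c1OC
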